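**Retrosynthetic overview**

- Target 16 ← bis(allyl ether) 15 by O-deallylation ← enone 11 through its tosylhydrazone 12: the C2' oxygen is removed reductively while the alkene moves from C3'=C4' to C2'=C3'.
- Feature used: ring C (C1'H–aryl, C2'H=C3'(CH3), C4'H2, C5'H2, C6'H–isopropyl) is a disguised 6-aryl-5-isopropyl-2-methylcyclohex-2-enone. A carbonyl at C2' makes the benzylic C1' epimerisable, so the trans C1'/C6' relation comes from equilibration and only C6' needs absolute control.
- Ring C ← [3+3] annulation: C1'–C6' by amine-catalysed Michael addition of the alpha-aryl beta-ketoester 6 to enal 7, C3'–C4' by aldol condensation, then loss of the tert-butyl ester.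
- 6 ← aryl iodide 4 + tert-butyl 3-oxopentanoate 5 (copper catalysis); 4 ← magnolol 1 by mono-allylation, ortho-iodination and allylation.
- Ring order: rings A and B are bought as magnolol; ring C is the only ring built (step 5).

Key step: step 5

Remark on protecting groups: the phenols are carried as allyl ethers instead of acetal ethers. Step 5 ends in hot p-TsOH, where a freed ortho phenol would condense with the C2' ketone to a benzofuran, and allyl ethers can be removed at the end without acid, which keeps the ortho phenol from adding to the C2'=C3' alkene.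

Remark on stereochemistry: the target (1'R,6'R) has aryl and isopropyl trans on ring C; this is assumed to be the more stable arrangement in enone 11. Ring B is the phenol ring that carries ring C at C3; ring A is the other one.

**Route**

Step 1
Reactants: 1 magnolol
Product: 2 2'-(allyloxy)-5,5'-diallylbiphenyl-2-ol (mono-allyl ether of magnolol)
Conditions: allyl bromide (1.05 equiv), K2CO3 (1.1 equiv), acetone, rt
Reagents that add atoms: allyl bromide, C=CCBr
Why: Williamson ether synthesis; the first phenol of a 2,2'-biphenol is much more acidic than the second because its phenoxide is held by the neighbouring O–H hydrogen bond, so one equivalent of weak base and halide should stop largely at the mono-ether, with unreacted 1 recoverable.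

Step 2
Reactants: 2 mono-allyl ether of magnolol
Product: 3 2'-(allyloxy)-5,5'-diallyl-3-iodobiphenyl-2-ol
Conditions: I2 (1.05 equiv), morpholine (3 equiv), CH2Cl2, 0 °C to rt; aq. Na2S2O3
Reagents that add atoms: iodine, II
Why: Electrophilic aromatic iodination by the amine–iodine complex, which attacks only the free phenol ring (ring B); its para position carries the allyl group and one ortho position the biaryl bond, so C3 is the only open site, and isolated alkenes and the ether ring should not react under these mild conditions.

Step 3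
Reactants: 3 iodophenol
Product: 4 2,2'-bis(allyloxy)-5,5'-diallyl-3-iodobiphenyl
Conditions: allyl bromide (1.5 equiv), K2CO3 (2 equiv), DMF, 40 °C
Reagents that add atoms: allyl bromide, C=CCBr
Why: Williamson ether synthesis on the remaining, hindered phenol; the small, reactive allyl halide in a dipolar solvent should alkylate it cleanly on oxygen.

Step 4
Reactants: 4 aryl iodide; 5 tert-butyl 3-oxopentanoate
Product: 6 tert-butyl 2-[2,2'-bis(allyloxy)-5,5'-diallylbiphenyl-3-yl]-3-oxopentanoate (racemic at C2, largely enolised)
Conditions: 5 (2 equiv), CuI (20 mol%), L-proline (40 mol%), Cs2CO3 (4 equiv), DMSO, 40–50 °C, argon; aq. NH4Cl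
Reagents that add atoms: tert-butyl 3-oxopentanoate (5), CCC(=O)CC(=O)OC(C)(C)C
Why: Copper-catalysed arylation of an active methylene compound (Ullmann–Hurtley type coupling); the amino-acid-ligated CuI couples the aryl iodide with the caesium enolate of 5 at a temperature at which the product, stored as its enolate, should keep its acyl group, and the non-radical pathway should leave the ortho allyl ether alone.

Step 5
Reactants: 6 alpha-aryl beta-ketoester; 7 (E)-4-methylpent-2-enal
Product: 11 (5R,6S)-6-[2,2'-bis(allyloxy)-5,5'-diallylbiphenyl-3-yl]-2-methyl-5-(propan-2-yl)cyclohex-2-en-1-one (trans enone), via Michael adduct 8 (not isolated), via annulated tert-butyl ester 9 (not isolated), via beta-keto acid 10 (not isolated)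
Conditions: (R)-diphenylprolinol trimethylsilyl ether (20 mol%), PhCO2H (20 mol%), 7 (2 equiv), toluene, rt; then p-TsOH·H2O (0.5 equiv), toluene, 80 °C
Reagents that add atoms: (E)-4-methylpent-2-enal (7), CC(C)/C=C/C=O
Why: Proposed new method: the amine-catalysed Michael addition of beta-ketoesters to enals with acid-driven aldol condensation and decarboxylation is the closest known reaction type (established for alpha-unsubstituted tert-butyl beta-ketoesters), and it is extended here to an acyclic alpha-aryl beta-ketoester that must form a fully substituted carbon; the reasoning is that 6 is strongly enolised and acidic, so the benzoate-buffered amine system should hold enough soft enol/enolate to add to the beta-carbon of the E,s-trans iminium ion of 7 (C1'–C6' bond), giving 8 after hydrolysis. p-TsOH then enolises the ethyl ketone, the only side that can enolise because C1' is quaternary, and its CH2 carbon closes ring C on the aldehyde by a 6-(enolendo)-exo-trig aldol addition (C3'–C4' bond); dehydration gives 9, acidolysis of the tert-butyl ester releases isobutene, and 10 loses CO2. C6' is set by the catalyst: the CPh2(OSiMe3) arm of the (R)-amine covers the Re face of the iminium beta-carbon, so the enol bonds to the Si face and C6' becomes R. C1' is set by thermodynamic control: after decarboxylation it is benzylic and alpha to the C2' ketone and should equilibrate through the enol under the acid to the trans isomer with aryl and isopropyl both equatorial. The step needs 1,4- over 1,2-addition and C- over O-alkylation, which iminium activation and the soft donor secure, and it needs a single aldol regiochemistry, which the blocked C1' secures. The ortho oxygen must stay masked, since a free phenol would condense with the C2' ketone to a benzofuran, and the allyl ethers should withstand the acid.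

Step 6
Reactants: 11 trans enone
Product: 12 N'-[(5R,6S)-6-[2,2'-bis(allyloxy)-5,5'-diallylbiphenyl-3-yl]-2-methyl-5-(propan-2-yl)cyclohex-2-en-1-ylidene]-4-methylbenzenesulfonohydrazide (tosylhydrazone)
Conditions: TsNHNH2 (1.3 equiv), AcOH (cat.), EtOH, 50 °C
Reagents that add atoms: 4-methylbenzenesulfonohydrazide, Cc1ccc(cc1)S(=O)(=O)NN
Why: Carbonyl condensation to the tosylhydrazone by 1,2-addition at C2'; weakly acidic conditions are chosen so that the trans arrangement at C1' is kept, and C6' is not involved.

Step 7
Reactants: 12 tosylhydrazone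
Product: 15 2,2'-bis(allyloxy)-5,5'-diallyl-3-[(1R,6R)-3-methyl-6-(propan-2-yl)cyclohex-2-en-1-yl]biphenyl, via N-boryl tosylhydrazine 13 (not isolated), via allylic diazene 14 (not isolated)
Conditions: catecholborane (2.5 equiv), CHCl3, 0 °C; then NaOAc·3H2O (5 equiv), 60 °C
Reagents that add atoms: none
Why: Reductive 1,3-transposition of an enone tosylhydrazone: catecholborane delivers hydride to C2', acetate releases sulfinate to give the allylic diazene, and this loses N2 by a retro-ene hydrogen shift that places H on C4' and the alkene at C2'=C3'; C1' and C6' are not touched, and terminal alkenes should not be hydroborated by catecholborane at this temperature.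

Step 8
Reactants: 15 bis(allyl ether)
Product: 16 5,5'-diallyl-3-[(1R,6R)-3-methyl-6-(propan-2-yl)cyclohex-2-en-1-yl]biphenyl-2,2'-diol (target)
Conditions: Pd(PPh3)4 (5 mol%), K2CO3 (3 equiv), MeOH–THF (degassed), rt; aq. NH4Cl
Reagents that add atoms: none
Why: Tsuji–Trost deallylation: zerovalent palladium ionises only the aryl allyl ethers to pi-allyl complexes that methanol/methoxide captures, whereas the C-allyl groups and the ring C alkene carry no leaving group; the non-acidic conditions avoid addition of the ortho phenol to the C2'=C3' alkene.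

**Compound list**

1 | magnolol (5,5'-diallylbiphenyl-2,2'-diol) | C=CCc1ccc(O)c(-c2cc(CC=C)ccc2O)c1 | starting material
2 | 2'-(allyloxy)-5,5'-diallylbiphenyl-2-ol | C=CCc1ccc(O)c(-c2cc(CC=C)ccc2OCC=C)c1 | intermediate
3 | 2'-(allyloxy)-5,5'-diallyl-3-iodobiphenyl-2-ol | C=CCc1cc(I)c(O)c(-c2cc(CC=C)ccc2OCC=C)c1 | intermediate
4 | 2,2'-bis(allyloxy)-5,5'-diallyl-3-iodobiphenyl | C=CCOc1ccc(CC=C)cc1-c1cc(CC=C)cc(I)c1OCC=C | intermediate
5 | tert-butyl 3-oxopentanoate | CCC(=O)CC(=O)OC(C)(C)C | starting material
6 | tert-butyl 2-[2,2'-bis(allyloxy)-5,5'-diallylbiphenyl-3-yl]-3-oxopentanoate (racemic at C2) | CCC(=O)C(C(=O)OC(C)(C)C)c1cc(CC=C)cc(-c2cc(CC=C)ccc2OCC=C)c1OCC=C | intermediate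
7 | (E)-4-methylpent-2-enal | CC(C)/C=C/C=O | starting material
8 | tert-butyl (3R)-2-[2,2'-bis(allyloxy)-5,5'-diallylbiphenyl-3-yl]-5-oxo-2-propanoyl-3-(propan-2-yl)pentanoate (Michael adduct, C2 epimers) | CCC(=O)C(C(=O)OC(C)(C)C)([C@H](CC=O)C(C)C)c1cc(CC=C)cc(-c2cc(CC=C)ccc2OCC=C)c1OCC=C | intermediate
9 | tert-butyl (6R)-1-[2,2'-bis(allyloxy)-5,5'-diallylbiphenyl-3-yl]-3-methyl-2-oxo-6-(propan-2-yl)cyclohex-3-ene-1-carboxylate (C1 epimers) | CC1=CC[C@H](C(C)C)C(C(=O)OC(C)(C)C)(c2cc(CC=C)cc(-c3cc(CC=C)ccc3OCC=C)c2OCC=C)C1=O | intermediate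
10 | (6R)-1-[2,2'-bis(allyloxy)-5,5'-diallylbiphenyl-3-yl]-3-methyl-2-oxo-6-(propan-2-yl)cyclohex-3-ene-1-carboxylic acid (C1 epimers) | CC1=CC[C@H](C(C)C)C(C(=O)O)(c2cc(CC=C)cc(-c3cc(CC=C)ccc3OCC=C)c2OCC=C)C1=O | intermediate
11 | (5R,6S)-6-[2,2'-bis(allyloxy)-5,5'-diallylbiphenyl-3-yl]-2-methyl-5-(propan-2-yl)cyclohex-2-en-1-one (aryl and isopropyl trans) | C=CCc1ccc(OCC=C)c(-c2cc(CC=C)cc([C@H]3C(=O)C(C)=CC[C@@H]3C(C)C)c2OCC=C)c1 | intermediate
12 | tosylhydrazone of 11 (5R,6S; C=N geometry not defined) | C=CCc1ccc(OCC=C)c(-c2cc(CC=C)cc([C@H]3C(=NNS(=O)(=O)c4ccc(C)cc4)C(C)=CC[C@@H]3C(C)C)c2OCC=C)c1 | intermediate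
13 | N'-(1,3,2-benzodioxaborol-2-yl)-N'-[(5R,6S)-6-aryl-2-methyl-5-(propan-2-yl)cyclohex-2-en-1-yl]-4-methylbenzenesulfonohydrazide (aryl = 2,2'-bis(allyloxy)-5,5'-diallylbiphenyl-3-yl; C1 epimers) | C=CCc1ccc(OCC=C)c(-c2cc(CC=C)cc([C@H]3C(N(NS(=O)(=O)c4ccc(C)cc4)B4Oc5ccccc5O4)C(C)=CC[C@@H]3C(C)C)c2OCC=C)c1 | intermediate
14 | [(5R,6S)-6-aryl-2-methyl-5-(propan-2-yl)cyclohex-2-en-1-yl]diazene (aryl as in 13; C1 epimers) | C=CCc1ccc(OCC=C)c(-c2cc(CC=C)cc([C@H]3C(N=N)C(C)=CC[C@@H]3C(C)C)c2OCC=C)c1 | intermediate
15 | 2,2'-bis(allyloxy)-5,5'-diallyl-3-[(1R,6R)-3-methyl-6-(propan-2-yl)cyclohex-2-en-1-yl]biphenyl | C=CCc1ccc(OCC=C)c(-c2cc(CC=C)cc([C@H]3C=C(C)CC[C@@H]3C(C)C)c2OCC=C)c1 | intermediate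
16 | 5,5'-diallyl-3-[(1R,6R)-3-methyl-6-(propan-2-yl)cyclohex-2-en-1-yl]biphenyl-2,2'-diol | C=CCc1ccc(O)c(-c2cc(CC=C)cc([C@H]3C=C(C)CC[C@@H]3C(C)C)c2O)c1 | target

**Step count**

Total steps: 8. Longest linear sequence: 8 steps (from magnolol 1; 5 and 7 are purchased).

**Steps most likely to fail, with fallbacks**

Step 5. The addition may stall or run backwards, because the bond forms at a fully substituted donor carbon next to the branched beta-carbon of the iminium ion; the enal would then be consumed by dienamine self-condensation, and a background base-catalysed addition could erode facial selectivity. The fallback uses known chemistry, sets out from magnolol 1 and comes back at target 16. (R)-Piperitone is reduced (NaBH4, CeCl3·7H2O, MeOH, 0 °C; Luche reduction) to (6R)-piperitol F1. An excess of 1 is then alkylated with F1 under p-TsOH or BF3·OEt2 catalysis with MgSO4 in CH2Cl2 at low temperature (Friedel–Crafts allylation through the piperityl cation, the established way to terpenyl phenols of this type). The arene should attack the secondary terminus of the cation anti to the isopropyl group, at the only free position ortho to a hydroxyl. This would give 16 directly, with C6' taken from the terpene and C1' set trans; the reaction would be stopped early to avoid acid-induced ether formation.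

Step 6. Condensation at the hindered C2' carbonyl may be incomplete, and C1' may epimerise through the ene-hydrazine, since allylic strain with the N–NHTs group can favour an axial aryl group. The fallback sets out from enone 11 and comes back at 15. Luche reduction (NaBH4, CeCl3·7H2O, MeOH, −20 °C) should give the allylic alcohol (5R,6S)-6-aryl-2-methyl-5-(propan-2-yl)cyclohex-2-en-1-ol F2. A Mitsunobu reaction with 2-nitrobenzenesulfonylhydrazide (PPh3, DEAD, THF, −30 °C) should then give the N-allylic sulfonylhydrazine F3. On warming to rt this loses 2-nitrobenzenesulfinic acid to form the allylic diazene 14, which expels N2 with the same alkene shift and gives 15. No carbonyl derivative is heated in this sequence, so C1' is not put at risk.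

Step 4. The arylated product may lose its propanoyl group by retro-Claisen cleavage under the basic coupling conditions. The fallback sets out from 4 and 5 and comes back at 6, and it makes use of that cleavage. The copper coupling is run hot and wet (CuI, L-proline, Cs2CO3, DMSO with added water, 80 °C) until deacylation is complete, which should give tert-butyl 2-[2,2'-bis(allyloxy)-5,5'-diallylbiphenyl-3-yl]acetate F4. F4 is then C-acylated (LiN(SiMe3)2, 2.2 equiv, THF, −78 °C; propanoyl chloride; crossed Claisen acylation) to give 6.

**Further compounds**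

F1 | step 5 | (6R)-3-methyl-6-(propan-2-yl)cyclohex-2-en-1-ol (piperitol, C1 epimers) | CC1=CC(O)[C@@H](C(C)C)CC1
F2 | step 6 | (5R,6S)-6-[2,2'-bis(allyloxy)-5,5'-diallylbiphenyl-3-yl]-2-methyl-5-(propan-2-yl)cyclohex-2-en-1-ol (C1 epimers) | C=CCc1ccc(OCC=C)c(-c2cc(CC=C)cc([C@H]3C(O)C(C)=CC[C@@H]3C(C)C)c2OCC=C)c1
F3 | step 6 | N-[(5R,6S)-6-[2,2'-bis(allyloxy)-5,5'-diallylbiphenyl-3-yl]-2-methyl-5-(propan-2-yl)cyclohex-2-en-1-yl]-2-nitrobenzenesulfonohydrazide (C1 epimers) | C=CCc1ccc(OCC=C)c(-c2cc(CC=C)cc([C@H]3C(N(N)S(=O)(=O)c4ccccc4[N+](=O)[O-])C(C)=CC[C@@H]3C(C)C)c2OCC=C)c1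
F4 | step 4 | tert-butyl 2-[2,2'-bis(allyloxy)-5,5'-diallylbiphenyl-3-yl]acetate | CC(C)(C)OC(=O)Cc1cc(CC=C)cc(-c2cc(CC=C)ccc2OCC=C)c1OCC=C
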